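**Plan**

1. Numbering: C1 (CH–aryl), C2 and C3 (CH–CH2OH), C4 (CH2), ring fusion C4a/C8a; ring A = C4a–C5(OMe)–C6(OMe)–C7(OH)–C8–C8a, ring B = C1–C4/C4a/C8a. Retrosynthesis: diol ⇒ 2,3-diester; ring B is cut at C4–C4a (C4 as a formyl carbon), then C3–C4 (formate), C2–C3 (bromoacetate), C1–pendant aryl (conjugate arylation), C1=C2 (Wittig).
2. Forward: ring A aldehyde → C8 bromide → cinnamate → 3,3-diarylpropanoate (C1 set) → succinate → formylsuccinate → acid closure of ring B at C4–C4a → one hydrogenation/hydrogenolysis → equilibration → LiAlH4.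
3. Enabling feature: C4a is para to the C7 hydroxyl and ortho to the C5 methoxy group (cooperative, resorcinol-type activation), so an electrophilic C4 tethered through C1–C2–C3 closes ring B there; C8, the only other carbon ortho to C8a, carries a temporary Br.
4. Stereochemistry: C1 from the Rh/chiral-diene 1,4-arylation; C2 and C3 by NaOMe equilibration of the diester to the all-trans isomer dictated by the non-epimerisable C1.
5. Helpers: Br at C8, MOM on O7 (removed in the key step), Bn on O4′; Br and Bn leave in the same operation that saturates C3=C4.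

Key step: step 7

Assumption: in step 4 the antipode of the chiral diene ligand is the one that, by the accepted model for Rh–diene arylation of (E)-cinnamates, delivers the aryl group to the Si face of C-β; both antipodes are available.

Step 1
Reactants: 1 3-hydroxy-4,5-dimethoxybenzaldehyde
Product: 2 2-bromo-3-hydroxy-4,5-dimethoxybenzaldehyde
Conditions: Br2 (1.05 equiv), NaOAc, AcOH, 15–20 °C
Reagents that add atoms: bromine, BrBr
Why: Electrophilic aromatic bromination directed by the free phenol should occur at C2, ortho to OH, para to the 5-OMe and between OH and CHO, as in the bromination of isovanillin; this carbon becomes C8 and the Br blocks it.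

Step 2
Reactants: 2 2-bromo-3-hydroxy-4,5-dimethoxybenzaldehyde
Product: 3 2-bromo-4,5-dimethoxy-3-(methoxymethoxy)benzaldehyde
Conditions: MOMCl, iPr2NEt, CH2Cl2, 0 → 25 °C
Reagents that add atoms: chloromethyl methyl ether, COCCl
Why: O-alkylation of the phenol (MOM ether formation) masks the acidic OH for the enolate steps and gives a base-stable, acid-labile acetal.

Step 3
Reactants: 3 2-bromo-4,5-dimethoxy-3-(methoxymethoxy)benzaldehyde; 4 methyl (triphenyl-λ5-phosphanylidene)acetate
Product: 5 methyl (2E)-3-[2-bromo-4,5-dimethoxy-3-(methoxymethoxy)phenyl]prop-2-enoate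
Conditions: toluene, 80 °C
Reagents that add atoms: none
Why: Wittig olefination with a stabilised ylide should give the (E)-cinnamate and tolerates the aryl bromide and the acetal.

Step 4
Reactants: 5 methyl (2E)-3-[2-bromo-4,5-dimethoxy-3-(methoxymethoxy)phenyl]prop-2-enoate; 6 [4-(benzyloxy)-3-methoxyphenyl]boronic acid
Product: 7 methyl (3R)-3-[4-(benzyloxy)-3-methoxyphenyl]-3-[2-bromo-4,5-dimethoxy-3-(methoxymethoxy)phenyl]propanoate
Conditions: [RhCl(C2H4)2]2 (2.5 mol %), chiral diene Ph-bod* (5.5 mol %, antipode for Si-face arylation), KOH (0.5 equiv), dioxane/H2O 10:1, 50 °C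
Reagents that add atoms: none
Why: Rh(I)-catalysed asymmetric 1,4-addition of an arylboronic acid (Hayashi–Miyaura reaction), in which the chiral diene–Rh–aryl complex carbometalates the Si face of C-β and so sets C1 as (R) before the Rh enolate is protonated; aryl bromides and acetals are tolerated.

Step 5
Reactants: 7 methyl (3R)-3-[4-(benzyloxy)-3-methoxyphenyl]-3-[2-bromo-4,5-dimethoxy-3-(methoxymethoxy)phenyl]propanoate
Product: 8 dimethyl 2-{(R)-[4-(benzyloxy)-3-methoxyphenyl][2-bromo-4,5-dimethoxy-3-(methoxymethoxy)phenyl]methyl}butanedioate (both C2 epimers)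
Conditions: LDA, THF, −78 °C; BrCH2CO2Me, DMPU, −78 → −30 °C
Reagents that add atoms: methyl bromoacetate, COC(=O)CBr
Why: Ester enolate alkylation with a reactive α-bromo ester forms the C2–C3 bond; the C2 configuration is left open because it is corrected in step 9.

Step 6
Reactants: 8 dimethyl 2-{(R)-[4-(benzyloxy)-3-methoxyphenyl][2-bromo-4,5-dimethoxy-3-(methoxymethoxy)phenyl]methyl}butanedioate
Product: 9 dimethyl 2-{(R)-[4-(benzyloxy)-3-methoxyphenyl][2-bromo-4,5-dimethoxy-3-(methoxymethoxy)phenyl]methyl}-3-formylbutanedioate (aldehyde/enol tautomers, epimers)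
Conditions: NaH (3 equiv), HCO2Me (10 equiv), cat. MeOH, THF, 0 → 25 °C; AcOH quench
Reagents that add atoms: methyl formate, COC=O
Why: Crossed Claisen condensation (formylation) is reversible and is funnelled to C3, because only the C3 methylene can give the stabilised enolate of a β-formyl ester, whereas formylation at the tertiary C2 would be undone by retro-Claisen cleavage.

Step 7
Reactants: 9 dimethyl 2-{(R)-[4-(benzyloxy)-3-methoxyphenyl][2-bromo-4,5-dimethoxy-3-(methoxymethoxy)phenyl]methyl}-3-formylbutanedioate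
Product: 12 dimethyl (1R)-1-[4-(benzyloxy)-3-methoxyphenyl]-8-bromo-7-hydroxy-5,6-dimethoxy-1,2-dihydronaphthalene-2,3-dicarboxylate, via free phenol 10 (not isolated), via C4 carbinol 11 (not isolated)
Conditions: HCl in MeOH (1.25 M), 25 °C; concentrate; TFA/CH2Cl2 1:4, 0 → 25 °C
Reagents that add atoms: none
Why: Methanolic HCl cleaves the MOM acetal to phenol 10, and in TFA the protonated formyl carbon C4 is attacked by C4a of ring A to give, after loss of the C4a proton, carbinol 11, which ionises easily because C4 is para-hydroxybenzylic (quinone-methide-like cation) and loses H3 to give the conjugated ester 12. The closest known reaction type is the Bradsher-type acid cyclodehydration of α-formyl-γ-arylbutyrates to 3,4-dihydro-2-naphthoates, together with the phenolic Pomeranz–Fritsch–Bobbitt closure. Ring B (C1–C2–C3–C4–C4a–C8a) closes in the 6-exo-trig mode of an intramolecular Friedel–Crafts hydroxyalkylation, the C=O being exocyclic to the new ring. No lasting stereocentre is created (C4 of 11 is transient, C3 becomes sp2), C1 is not touched, and C2/C3 are set later under thermodynamic control. The step needs site selectivity on ring A, secured because C8 carries Br so that C4a is the only free position and is para to C7–OH and ortho to C5–OMe. It also needs chemoselectivity over the pendant ring, which should follow from the cooperative two-oxygen activation of C4a against the single para-methoxy activation of C6′ in the catechol-type pendant ring, helped by the weak and therefore selective electrophile.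

Step 8
Reactants: 12 dimethyl (1R)-1-[4-(benzyloxy)-3-methoxyphenyl]-8-bromo-7-hydroxy-5,6-dimethoxy-1,2-dihydronaphthalene-2,3-dicarboxylate
Product: 13 dimethyl (1R)-7-hydroxy-1-(4-hydroxy-3-methoxyphenyl)-5,6-dimethoxy-1,2,3,4-tetrahydronaphthalene-2,3-dicarboxylate (C2/C3 epimer mixture)
Conditions: H2 (3 atm), 10% Pd/C, NaOAc, MeOH/EtOAc, 25 °C
Reagents that add atoms: none
Why: Heterogeneous catalytic hydrogenation should saturate the trisubstituted C3=C4 bond and, in the same operation, cleave the benzyl ether and the C8–Br bond by hydrogenolysis (NaOAc takes up HBr); C3 forms without control and is corrected in step 9.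

Step 9
Reactants: 13 dimethyl (1R)-7-hydroxy-1-(4-hydroxy-3-methoxyphenyl)-5,6-dimethoxy-1,2,3,4-tetrahydronaphthalene-2,3-dicarboxylate
Product: 14 dimethyl (1R,2S,3S)-7-hydroxy-1-(4-hydroxy-3-methoxyphenyl)-5,6-dimethoxy-1,2,3,4-tetrahydronaphthalene-2,3-dicarboxylate
Conditions: NaOMe (5 equiv), MeOH, 60 °C; AcOH quench
Reagents that add atoms: none
Why: Base-mediated epimerisation through the two ester enolates should converge on the all-trans (all-pseudo-equatorial) diester, in which the non-enolisable C1 dictates C2 (trans to the aryl group) and C2 dictates C3.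

Step 10
Reactants: 14 dimethyl (1R,2S,3S)-7-hydroxy-1-(4-hydroxy-3-methoxyphenyl)-5,6-dimethoxy-1,2,3,4-tetrahydronaphthalene-2,3-dicarboxylate
Product: 15 (6S,7S,8R)-8-(4-hydroxy-3-methoxyphenyl)-6,7-bis(hydroxymethyl)-3,4-dimethoxy-5,6,7,8-tetrahydronaphthalen-2-ol (target)
Conditions: LiAlH4 (excess), THF, 0 → 50 °C; Rochelle salt work-up
Reagents that add atoms: none
Why: LiAlH4 reduction of both esters to primary alcohols, with the phenols carried as aluminium phenoxides, should leave the three stereocentres unchanged.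

**Compound list**

1 | 3-hydroxy-4,5-dimethoxybenzaldehyde | O=Cc1cc(O)c(OC)c(OC)c1 | starting material
2 | 2-bromo-3-hydroxy-4,5-dimethoxybenzaldehyde | O=Cc1c(Br)c(O)c(OC)c(OC)c1 | intermediate
3 | 2-bromo-4,5-dimethoxy-3-(methoxymethoxy)benzaldehyde | O=Cc1c(Br)c(OCOC)c(OC)c(OC)c1 | intermediate
4 | methyl (triphenyl-λ5-phosphanylidene)acetate | COC(=O)C=P(c1ccccc1)(c1ccccc1)c1ccccc1 | starting material
5 | methyl (2E)-3-[2-bromo-4,5-dimethoxy-3-(methoxymethoxy)phenyl]prop-2-enoate | COC(=O)/C=C/c1c(Br)c(OCOC)c(OC)c(OC)c1 | intermediate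
6 | [4-(benzyloxy)-3-methoxyphenyl]boronic acid | OB(O)c1ccc(OCc2ccccc2)c(OC)c1 | starting material
7 | methyl (3R)-3-[4-(benzyloxy)-3-methoxyphenyl]-3-[2-bromo-4,5-dimethoxy-3-(methoxymethoxy)phenyl]propanoate | COC(=O)C[C@H](c1ccc(OCc2ccccc2)c(OC)c1)c1c(Br)c(OCOC)c(OC)c(OC)c1 | intermediate
8 | dimethyl 2-{(R)-[4-(benzyloxy)-3-methoxyphenyl][2-bromo-4,5-dimethoxy-3-(methoxymethoxy)phenyl]methyl}butanedioate (C2 epimers) | COC(=O)CC(C(=O)OC)[C@H](c1ccc(OCc2ccccc2)c(OC)c1)c1c(Br)c(OCOC)c(OC)c(OC)c1 | intermediate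
9 | dimethyl 2-{(R)-[4-(benzyloxy)-3-methoxyphenyl][2-bromo-4,5-dimethoxy-3-(methoxymethoxy)phenyl]methyl}-3-formylbutanedioate (tautomers, epimers) | COC(=O)C(C=O)C(C(=O)OC)[C@H](c1ccc(OCc2ccccc2)c(OC)c1)c1c(Br)c(OCOC)c(OC)c(OC)c1 | intermediate
10 | dimethyl 2-{(R)-[4-(benzyloxy)-3-methoxyphenyl](2-bromo-3-hydroxy-4,5-dimethoxyphenyl)methyl}-3-formylbutanedioate | COC(=O)C(C=O)C(C(=O)OC)[C@H](c1ccc(OCc2ccccc2)c(OC)c1)c1c(Br)c(O)c(OC)c(OC)c1 | intermediate
11 | dimethyl (1R)-1-[4-(benzyloxy)-3-methoxyphenyl]-8-bromo-4,7-dihydroxy-5,6-dimethoxy-1,2,3,4-tetrahydronaphthalene-2,3-dicarboxylate | COC(=O)C1C(O)c2c(OC)c(OC)c(O)c(Br)c2[C@@H](c2ccc(OCc3ccccc3)c(OC)c2)C1C(=O)OC | intermediate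
12 | dimethyl (1R)-1-[4-(benzyloxy)-3-methoxyphenyl]-8-bromo-7-hydroxy-5,6-dimethoxy-1,2-dihydronaphthalene-2,3-dicarboxylate | COC(=O)C1=Cc2c(OC)c(OC)c(O)c(Br)c2[C@@H](c2ccc(OCc3ccccc3)c(OC)c2)C1C(=O)OC | intermediate
13 | dimethyl (1R)-7-hydroxy-1-(4-hydroxy-3-methoxyphenyl)-5,6-dimethoxy-1,2,3,4-tetrahydronaphthalene-2,3-dicarboxylate (C2/C3 epimers) | COC(=O)C1Cc2c(OC)c(OC)c(O)cc2[C@@H](c2ccc(O)c(OC)c2)C1C(=O)OC | intermediate
14 | dimethyl (1R,2S,3S)-7-hydroxy-1-(4-hydroxy-3-methoxyphenyl)-5,6-dimethoxy-1,2,3,4-tetrahydronaphthalene-2,3-dicarboxylate | COc1cc([C@@H]2c3cc(O)c(OC)c(OC)c3C[C@H](C(=O)OC)[C@H]2C(=O)OC)ccc1O | intermediate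
15 | (6S,7S,8R)-8-(4-hydroxy-3-methoxyphenyl)-6,7-bis(hydroxymethyl)-3,4-dimethoxy-5,6,7,8-tetrahydronaphthalen-2-ol | COc1cc([C@@H]2c3cc(O)c(OC)c(OC)c3C[C@H](CO)[C@H]2CO)ccc1O | target

Total step count: 10. Longest linear sequence: 10 steps (from 1).

**Steps most likely to fail**

Step 7. The ring may close through C6′ of the pendant ring (para to its methoxy group) instead of C4a, attack at the doubly flanked C4a may be slow, and the benzyl ether may be lost in acid. The fallback fixes the site by a carbon–iodine bond and reverses the polarity. It sets out from 9. Deformylative methylenation (aqueous formaldehyde, K2CO3, THF) should give dimethyl 2-{(R)-[4-(benzyloxy)-3-methoxyphenyl][2-bromo-4,5-dimethoxy-3-(methoxymethoxy)phenyl]methyl}-3-methylidenebutanedioate F1. Methanolic HCl should then remove the MOM group to give the phenol dimethyl 2-{(R)-[4-(benzyloxy)-3-methoxyphenyl](2-bromo-3-hydroxy-4,5-dimethoxyphenyl)methyl}-3-methylidenebutanedioate F2. Iodine and morpholine should iodinate the phenoxide ring at its only free position (C4a, para to OH) to give dimethyl 2-{(R)-[4-(benzyloxy)-3-methoxyphenyl](2-bromo-3-hydroxy-6-iodo-4,5-dimethoxyphenyl)methyl}-3-methylidenebutanedioate F3. With Bu3SnH and AIBN (benzene, 80 °C, slow addition) the C4a aryl radical should add 6-endo to the unsubstituted acrylate terminus C4 and, after hydrogen transfer, give dimethyl (1R)-1-[4-(benzyloxy)-3-methoxyphenyl]-8-bromo-7-hydroxy-5,6-dimethoxy-1,2,3,4-tetrahydronaphthalene-2,3-dicarboxylate F4 (C2/C3 epimers). F4 is put through the conditions of step 8, where only C–Br and O–Bn hydrogenolysis remain, and the route is rejoined at 13.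

Step 4. Arylation of the ortho-bromo cinnamate may be slow, boronic acid 6 may protodeboronate, and facial selectivity may be eroded. The fallback replaces catalyst control by a covalently bound oxazolidinone auxiliary. It sets out from 5. Saponification (LiOH, THF/H2O) should give (2E)-3-[2-bromo-4,5-dimethoxy-3-(methoxymethoxy)phenyl]prop-2-enoic acid F5. Activation as the mixed pivalic anhydride (PivCl, Et3N) and reaction with (4S)-4-phenyl-1,3-oxazolidin-2-one and LiCl should give (4S)-3-{(2E)-3-[2-bromo-4,5-dimethoxy-3-(methoxymethoxy)phenyl]prop-2-enoyl}-4-phenyl-1,3-oxazolidin-2-one F6. The Grignard reagent [4-(benzyloxy)-3-methoxyphenyl]magnesium bromide F7 is made from commercial 1-(benzyloxy)-4-bromo-2-methoxybenzene and Mg. With CuBr·SMe2 it should add to the chelated s-cis imide on the face opposite the phenyl group to give (4S)-3-{(3R)-3-[4-(benzyloxy)-3-methoxyphenyl]-3-[2-bromo-4,5-dimethoxy-3-(methoxymethoxy)phenyl]propanoyl}-4-phenyl-1,3-oxazolidin-2-one F8; the other antipode of the auxiliary would be used if the sense proved opposite. Methanolysis (MeOMgBr, MeOH, 0 °C) releases the auxiliary and returns to the route at 7.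

Step 8. On palladium the C3=C4 bond may migrate toward C2=C3 or C1=C2 before hydrogen is added, which would put the C1 configuration at risk; the dihydronaphthalene may also dehydrogenate to the naphthalene, or hydrogenolysis may stay incomplete. The fallback separates the events and uses a polar hydride for the alkene. It sets out from 12. Copper hydride conjugate reduction (Cu(OAc)2/bisphosphine cat., polymethylhydrosiloxane, tBuOH, toluene) should reduce only C3=C4 and give dimethyl (1R)-1-[4-(benzyloxy)-3-methoxyphenyl]-8-bromo-7-hydroxy-5,6-dimethoxy-1,2,3,4-tetrahydronaphthalene-2,3-dicarboxylate F9 (C2/C3 epimers, the same constitution as F4). Hydrogenolysis (H2, Pd/C, NaOAc) then removes Br and Bn without an alkene present and returns to the route at 13.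

**Further compounds**

F1 | step 7 | dimethyl 2-{(R)-[4-(benzyloxy)-3-methoxyphenyl][2-bromo-4,5-dimethoxy-3-(methoxymethoxy)phenyl]methyl}-3-methylidenebutanedioate | COC(=O)C(=C)C(C(=O)OC)[C@H](c1ccc(OCc2ccccc2)c(OC)c1)c1c(Br)c(OCOC)c(OC)c(OC)c1
F2 | step 7 | dimethyl 2-{(R)-[4-(benzyloxy)-3-methoxyphenyl](2-bromo-3-hydroxy-4,5-dimethoxyphenyl)methyl}-3-methylidenebutanedioate | COC(=O)C(=C)C(C(=O)OC)[C@H](c1ccc(OCc2ccccc2)c(OC)c1)c1c(Br)c(O)c(OC)c(OC)c1
F3 | step 7 | dimethyl 2-{(R)-[4-(benzyloxy)-3-methoxyphenyl](2-bromo-3-hydroxy-6-iodo-4,5-dimethoxyphenyl)methyl}-3-methylidenebutanedioate | COC(=O)C(=C)C(C(=O)OC)[C@H](c1ccc(OCc2ccccc2)c(OC)c1)c1c(Br)c(O)c(OC)c(OC)c1I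
F4 | step 7 | dimethyl (1R)-1-[4-(benzyloxy)-3-methoxyphenyl]-8-bromo-7-hydroxy-5,6-dimethoxy-1,2,3,4-tetrahydronaphthalene-2,3-dicarboxylate | COC(=O)C1Cc2c(OC)c(OC)c(O)c(Br)c2[C@@H](c2ccc(OCc3ccccc3)c(OC)c2)C1C(=O)OC
F5 | step 4 | (2E)-3-[2-bromo-4,5-dimethoxy-3-(methoxymethoxy)phenyl]prop-2-enoic acid | OC(=O)/C=C/c1c(Br)c(OCOC)c(OC)c(OC)c1
F6 | step 4 | (4S)-3-{(2E)-3-[2-bromo-4,5-dimethoxy-3-(methoxymethoxy)phenyl]prop-2-enoyl}-4-phenyl-1,3-oxazolidin-2-one | O=C(/C=C/c1c(Br)c(OCOC)c(OC)c(OC)c1)N1[C@@H](c2ccccc2)COC1=O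
F7 | step 4 | [4-(benzyloxy)-3-methoxyphenyl]magnesium bromide | COc1cc([Mg]Br)ccc1OCc1ccccc1
F8 | step 4 | (4S)-3-{(3R)-3-[4-(benzyloxy)-3-methoxyphenyl]-3-[2-bromo-4,5-dimethoxy-3-(methoxymethoxy)phenyl]propanoyl}-4-phenyl-1,3-oxazolidin-2-one | O=C(C[C@H](c1ccc(OCc2ccccc2)c(OC)c1)c1c(Br)c(OCOC)c(OC)c(OC)c1)N1[C@@H](c2ccccc2)COC1=O
F9 | step 8 | dimethyl (1R)-1-[4-(benzyloxy)-3-methoxyphenyl]-8-bromo-7-hydroxy-5,6-dimethoxy-1,2,3,4-tetrahydronaphthalene-2,3-dicarboxylate | COC(=O)C1Cc2c(OC)c(OC)c(O)c(Br)c2[C@@H](c2ccc(OCc3ccccc3)c(OC)c2)C1C(=O)OC
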